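## Structural features

Sideritiflavone is a flavone: a benzene ring (ring A) is fused through C4a–C8a to a 4-pyranone (ring C), and a phenyl ring (ring B) is joined to it by the single bond C2–C1'. It has no stereogenic centre or axis, so the problem is one of constitution only. Ring A is fully substituted: O1 at C8a, methyl ethers at C8, C7 and C6, a free hydroxyl at C5 hydrogen-bonded to the C4 carbonyl, and C4 at C4a. Ring B carries a free catechol at C3' and C4'. The fragile parts are the catechol (easily oxidised to an ortho-quinone, above all when deprotonated), C2 of the pyranone (attack by hot alkoxide can open ring C) and the crowded vicinal methyl ethers of ring A (prone to Lewis-acid cleavage). The real difficulty is the oxygen pattern: six aryl oxygens on two rings, three methylated and three free, on top of a hexasubstituted ring A. The key step uses the fact that C2'–C3'–C4'–C5' of ring B, with oxygen on the two inner carbons, maps onto a 2,3-dioxygenated butadiene, while C1' and C6' can be the two carbons of an ethynyl group on C2. The catechol oxygens then arrive as silyl ethers and never as alkyl ethers, so ring B needs no ether differentiation.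

## Logic of the disconnections

**16 to 14 (through 15).** The two O–H bonds of the catechol are traced back to O–Si bonds, and the aromatic ring B to a cyclohexa-1,4-diene with two extra hydrogens at C2' and C5'. This lowers ring B to the oxidation level of an alkyne Diels–Alder adduct and keeps the protecting groups that the diene delivers. The forward step must stop the dehydrogenation at the catechol ether and remove silicon without base or oxidant.

**14 to 11 and 13.** The bonds C1'–C2' and C5'–C6' are cut. They lie 1,4 to each other in one ring across the C3'=C4' double bond, which is the retron of a [4+2] cycloaddition. The cut removes four carbons and both catechol oxygens as a symmetric unit and leaves a chromone with a two-carbon handle. It demands an alkyne electron-poor enough to react thermally, selectivity for the alkyne over C2=C3, and conditions free of acid, because 13 is a bis(silyl enol ether).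

**13 to 12.** Two O–Si bonds are cut, leading back to a bulk 1,2-diketone. The forward step must enolise both carbonyls outward without aldol self-condensation and must be worked up dry.

**11 to 9 (through 10).** The alkyne C–H is traced back to C–Si and the O5–H to O5–CH3. Both the terminal alkyne and a free peri hydroxyl are liabilities in the enolate chemistry that builds ring C. A methyl ether at C5 also means the ring A ketone needs only one free phenol. C5 is the one position where a methyl ether can be removed selectively, through chelation with the C4 carbonyl. The forward steps need a Lewis acid that distinguishes this ether from three others and spares the alkynylsilane, and a fluoride step that does not trigger conjugate addition to the ethynylchromone.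

**9 to 7 (through 8).** The O1–C2 bond is cut, and the C2=C3 unsaturation is traced to loss of water. This opens ring C to an ortho-hydroxyaryl 1,3-diketone. The phenol must add to the C=O faster than the diketone enol adds to the alkyne; the silyl group on the alkyne terminus is there to secure this.

**7 to 5 and 6.** The bond between the future C3 (acetyl methyl of 5) and the future C2 (ester carbon of 6) is cut. This gives an acetophenone holding every ring A oxygen and a commercial three-carbon alkynoate. The enolate must substitute at the acyl carbon and not add to the alkyne.

**5 to 3 (through 4).** The aryl–acyl bond C4a–C4 is cut and one flanking O–H is traced to O–CH3. Compound 3 has a single free position and two equivalent ortho ethers, so neither the acylation nor the demethylation poses a regiochemical question. The Lewis acid must stop after one ortho ether.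

**3 to 1 (through 2).** Two aryl C–O bonds are traced to C–Br and these to C–H. Compound 1 has only three of the five ring A oxygens, and its two most activated positions are exactly where the missing two must go. The double bromination must stop at the 4,6-dibromide and the copper-mediated exchange must go to completion at both positions.

## Other disconnections considered

**Alternative 1:** The cut is at the C6–O and C8–O bonds of the two outer methoxyls. Commercial luteolin A3 would be protected at the catechol as a diphenylmethylene ketal, methylated at O7 (the chelated 5-OH stays free) and brominated twice to give 6,8-dibromo-2-(2,2-diphenyl-1,3-benzodioxol-5-yl)-5-hydroxy-7-methoxy-4H-chromen-4-one A2. In the key step NaOMe with CuBr (monovalent copper) in DMF would exchange both bromines of A2 to give 3',4'-O-diphenylmethylene sideritiflavone A1, and acid hydrolysis of the ketal of A1 would finish the synthesis.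
- In its favour: the whole C15 skeleton is bought as A3, about five steps suffice, and copper-mediated methoxylation of aryl bromides is a broadly used reaction class. Because C6 and C8 end up identically substituted, an acid-induced opening and reclosure of ring C through the other ortho oxygen would be harmless.
- Against it: the finished 5-hydroxyflavone A2 is exposed to hot methoxide, which can attack C2 and open ring C. Ring A reacts as an electron-rich phenoxide, so exchange at two hindered positions may be slow and hydrodebromination may compete. Incomplete exchange would give mixtures that are hard to separate from A1.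
- Comparison: on step economy Alternative 1 is clearly better than the chosen plan (about half the steps). On mechanism its key step rests on known chemistry, whereas step 9 does not, which is also a point for the alternative. On structure the plans are about equal: the chosen plan fixes the ring A oxygens before the base-sensitive pyranone exists, while the alternative needs a catechol ketal that survives hot base, which it should. The chosen plan's own merits are that the flavone never sees strong base at high temperature and that ring B is built, so ring B analogues would follow from other dienes.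

**Alternative 2:** The cut is at C4a–C5, with ring A assembled from a squarate-derived four-carbon unit and the enol ether double bond of a dihydropyran. Heating 4-[cis-4-(tert-butyldimethylsilyloxy)-2-(2,2-dimethyl-1,3-benzodioxol-5-yl)-3,4-dihydro-2H-pyran-6-yl]-2,3,4-trimethoxycyclobut-2-en-1-one A5 would open the four-membered ring to a dienylketene. A six-electron electrocyclisation and tautomerisation would then give racemic cis-4-(tert-butyldimethylsilyloxy)-2-(2,2-dimethyl-1,3-benzodioxol-5-yl)-6,7,8-trimethoxychroman-5-ol A4. Desilylation of A4, oxidation at C4, dehydrogenation across C2–C3 and acetonide removal would follow.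
- In its favour: the C5 hydroxyl of A4 is the former ketene carbonyl and is therefore distinct from the three methoxyls by construction. This is better than the chosen plan, which relies on a selective demethylation in step 6. The key step is neutral and thermal, and ring expansions of this kind have a broader precedent base than step 9, again a point for the alternative.
- Against it: about eleven to twelve linear steps; two stereocentres (C2 and C4) are made only to be erased; the oxidation level of ring C is adjusted twice; and A5 requires vinyl lithiation of a dihydropyran bearing an allylic silyloxy group and methylation of a hindered tertiary alkoxide.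
- Comparison: both plans build a ring by a pericyclic step. Alternative 2 is stronger on precedent and on oxygen differentiation. The chosen plan is stronger on step and redox economy, since it stays at the chromone oxidation level and needs a single dehydrogenation.

**Alternative 3:** The cut is at three bonds of ring C: C8a–O1, C4a–C4 and O1–C2. CsF would release the symmetric aryne from 2,3,4,5-tetramethoxy-6-(trimethylsilyl)phenyl trifluoromethanesulfonate A7. The carboxylate of 3-[3,4-bis(benzyloxy)phenyl]prop-2-ynoic acid A8 would add to the aryne, the aryl anion would attack its own acyl carbon (net insertion into C–O), and the phenoxide would close onto the ynone to give 3',4'-bis(benzyloxy)-5,6,7,8-tetramethoxyflavone A6. BCl3 would then remove both benzyl groups and the peri methyl group of A6 in one step.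
- In its favour: it is highly convergent, since ring C forms in one operation from the two fragments A7 and A8 of similar size. The symmetric aryne removes regiochemistry. The reaction class is known for simpler arynes, so precedent is better than for step 9. The one-step endgame from A6 is the equal or the better of steps 9 and 10.
- Against it: A7 is a hexasubstituted benzene that needs about five steps. Its aryne is electron-rich and flanked by two methoxyls. The phenoxide may close 5-exo to an aurone in competition with the 6-endo mode that leads to A6. The plan needs the same peri-demethylation as the chosen plan, so on that point the two are equal.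
- Comparison: the total step count is similar, and the longest linear sequence is shorter for Alternative 3 because it is convergent, which is a point for the alternative. The chosen plan has the simpler ring A chemistry: steps 1–3 are three robust operations on a symmetric arene.

Key step: step 9

Remark 1: the C5 oxygen is carried as a methyl ether up to 9 and released in step 6. A symmetric 2,6-dihydroxyacetophenone would need two ortho-demethylations and a trianion in the Claisen step; the key-step precursor 11 is unchanged.
Remark 2: 7 is drawn as the open diketone, although it should exist in equilibrium with its enol and its cyclic hemiketal 8. Compounds 14 and 15 are moisture-sensitive silyl ethers and are carried on without chromatography.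
Remark 3: in flavone numbering the two CH2 groups of 14 are C2' and C5' and the silyloxy-bearing carbons are C3' and C4', so dehydrogenation places the catechol correctly.

## Route

Step 1
Reactants: 1 1,2,3-trimethoxybenzene
Product: 2 1,5-dibromo-2,3,4-trimethoxybenzene
Conditions: NBS (2.1 equiv), MeCN, 0 °C → rt
Reagents that add atoms: N-bromosuccinimide, O=C1CCC(=O)N1Br
Why: Electrophilic aromatic bromination; each outer methoxy group directs para to itself (C4 and C6) while the twisted central ether donates little, so the two most activated positions should react and C5, meta to both outer ethers, should be left.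

Step 2
Reactants: 2 1,5-dibromo-2,3,4-trimethoxybenzene
Product: 3 pentamethoxybenzene
Conditions: NaOMe (6 equiv), CuBr (0.3 equiv), DMF–MeOH, 105 °C, N2
Reagents that add atoms: sodium methoxide, C[O-].[Na+]
Why: Ullmann-type methoxylation of aryl bromides mediated by monovalent copper; both C–Br bonds should be exchanged and the substrate offers no other electrophilic site.

Step 3
Reactants: 3 pentamethoxybenzene
Product: 5 1-(2-hydroxy-3,4,5,6-tetramethoxyphenyl)ethan-1-one, via 1-(pentamethoxyphenyl)ethan-1-one 4 (not isolated)
Conditions: AcCl (1.2 equiv), AlCl3 (2.5 equiv), CH2Cl2, 0 °C → rt; then 1 M HCl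
Reagents that add atoms: acetyl chloride, CC(Cl)=O
Why: Friedel–Crafts acylation at the only free position gives 4, whose AlCl3-bound carbonyl activates a neighbouring methoxy group for chelation-assisted O-demethylation. The two ortho ethers are equivalent, so one product is expected, and the chelated aluminium phenoxide should resist a second cleavage at this temperature.

Step 4
Reactants: 5 1-(2-hydroxy-3,4,5,6-tetramethoxyphenyl)ethan-1-one; 6 ethyl 3-(trimethylsilyl)propiolate
Product: 7 1-(2-hydroxy-3,4,5,6-tetramethoxyphenyl)-5-(trimethylsilyl)pent-4-yne-1,3-dione
Conditions: LiN(SiMe3)2 (3.1 equiv), THF, −78 → −20 °C; 6 (1.2 equiv), −78 → 0 °C; AcOH quench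
Reagents that add atoms: none
Why: Crossed Claisen condensation: the lithium phenoxide–enolate dianion of 5 attacks the ester carbonyl of 6, and the third equivalent of base turns the 1,3-diketone into its enolate, which draws the equilibrium forward. The silyl group at the alkyne terminus shields it from conjugate addition.

Step 5
Reactants: 7 1-(2-hydroxy-3,4,5,6-tetramethoxyphenyl)-5-(trimethylsilyl)pent-4-yne-1,3-dione
Product: 9 5,6,7,8-tetramethoxy-2-[(trimethylsilyl)ethynyl]-4H-chromen-4-one, via 2-hydroxy-5,6,7,8-tetramethoxy-2-[(trimethylsilyl)ethynyl]chroman-4-one 8 (not isolated)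
Conditions: conc. H2SO4 (cat.), AcOH, rt → 45 °C
Reagents that add atoms: none
Why: Acid-catalysed cyclodehydration of an ortho-hydroxyaryl 1,3-diketone, the closing stage of the Claisen and Baker–Venkataraman chromone syntheses. A 6-exo-trig addition of the phenol to the C3 carbonyl gives hemiketal 8 (one stereocentre at C2, racemic and lost at once), which eliminates water to the pyranone. The silyl group disfavours the competing 6-endo-dig attack of the enol oxygen on the alkyne.

Step 6
Reactants: 9 5,6,7,8-tetramethoxy-2-[(trimethylsilyl)ethynyl]-4H-chromen-4-one
Product: 10 5-hydroxy-6,7,8-trimethoxy-2-[(trimethylsilyl)ethynyl]-4H-chromen-4-one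
Conditions: BCl3 (1.5 equiv), CH2Cl2, −78 → 0 °C; then H2O
Reagents that add atoms: none
Why: Chelation-controlled Lewis-acid ether cleavage: boron binds the basic C4 carbonyl and the peri C5 oxygen in a six-membered chelate, so chloride should remove only the C5 methyl group. The ethers at C6–C8 lack this assistance, and the electron-poor alkynylsilane is a poor partner for electrophilic boron.

Step 7
Reactants: 10 5-hydroxy-6,7,8-trimethoxy-2-[(trimethylsilyl)ethynyl]-4H-chromen-4-one
Product: 11 2-ethynyl-5-hydroxy-6,7,8-trimethoxy-4H-chromen-4-one
Conditions: Bu4NF (1.1 equiv), AcOH (1.5 equiv), THF, −20 → 0 °C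
Reagents that add atoms: none
Why: Fluoride-induced protodesilylation of an alkynylsilane; the AcOH buffer protonates the acetylide at once and keeps nucleophiles from adding to the electrophilic ethynylchromone.

Step 8
Reactants: 12 2,3-butanedione
Product: 13 2,3-bis(trimethylsilyloxy)buta-1,3-diene
Conditions: Me3SiOTf (2.2 equiv), Et3N (2.6 equiv), Et2O, 0 °C → rt; distillation under reduced pressure
Reagents that add atoms: trimethylsilyl trifluoromethanesulfonate, C[Si](C)(C)OS(=O)(=O)C(F)(F)F
Why: Double soft enolisation and O-silylation of a 1,2-diketone with a silyl triflate and a tertiary amine should give the bis(silyl enol ether), which is the 2,3-dioxygenated diene.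

Step 9
Reactants: 11 2-ethynyl-5-hydroxy-6,7,8-trimethoxy-4H-chromen-4-one; 13 2,3-bis(trimethylsilyloxy)buta-1,3-diene
Product: 14 2-[4,5-bis(trimethylsilyloxy)cyclohexa-1,4-dien-1-yl]-5-hydroxy-6,7,8-trimethoxy-4H-chromen-4-one
Conditions: 13 (3 equiv), BHT (cat.), PhMe, sealed tube, 130 °C, Ar; volatiles removed, crude used directly
Reagents that add atoms: none
Why: Proposed new method: a thermal, concerted but asynchronous [4π+2π] cycloaddition is expected between the s-cis form of 13, whose HOMO is raised by two silyloxy groups, and the terminal C≡C of 11, whose LUMO is lowered by conjugation through C2=C3 to the hydrogen-bonded C4 carbonyl (a vinylogous ynone), with bonding more advanced at the unsubstituted alkyne carbon. The closest known reaction type is the Diels–Alder reaction of 2,3-bis(silyloxy)butadienes with acetylenic esters and ketones, whose cyclohexa-1,4-diene adducts are dehydrogenated to catechol ethers; an ethynyl group activated only through a chromone has no counterpart there. Ring B is closed as a six-membered carbocycle by an intermolecular [4+2] annulation in which C1'–C2' and C5'–C6' form suprafacially on both partners in one step, giving the 1,4-diene with the enediol bis(silyl ether) at C3'–C4'. No stereocentre is created. The step needs site selectivity for the alkyne over the ring C alkene: C2=C3 is trisubstituted, receives electron density from O1 and belongs to a pyranone with aromatic character, whereas the alkyne is terminal and unhindered. Regiochemistry does not arise because 13 is constitutionally symmetric. No Lewis acid is used, since it would divert the silyl enol ether into Mukaiyama-type additions, and the excess of 13 covers any slow protodesilylation by the chelated, weakly acidic 5-OH. The adduct offers 13 no second activated π bond, so over-addition is not expected.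

Step 10
Reactants: 14 2-[4,5-bis(trimethylsilyloxy)cyclohexa-1,4-dien-1-yl]-5-hydroxy-6,7,8-trimethoxy-4H-chromen-4-one
Product: 16 sideritiflavone [2-(3,4-dihydroxyphenyl)-5-hydroxy-6,7,8-trimethoxy-4H-chromen-4-one], via 2-[3,4-bis(trimethylsilyloxy)phenyl]-5-hydroxy-6,7,8-trimethoxy-4H-chromen-4-one 15 (not isolated)
Conditions: DDQ (1.05 equiv), PhMe, 0 °C → rt; aq Na2S2O4 wash; then 1 M HCl, MeOH–THF, rt
Reagents that add atoms: none
Why: Quinone dehydrogenation of a 1,4-cyclohexadiene (hydride abstraction from a doubly allylic CH2 next to the enol ether, then proton loss) should give arene 15. Acidic methanolysis then cleaves the aryl silyl ethers, and any 5-O-silyl ether, under non-basic conditions that spare the catechol; the reductive wash removes residual oxidant before the catechol is set free.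

## Compound list

1 | 1,2,3-trimethoxybenzene | COc1cccc(OC)c1OC | starting material
2 | 1,5-dibromo-2,3,4-trimethoxybenzene | COc1c(Br)cc(Br)c(OC)c1OC | intermediate
3 | pentamethoxybenzene | COc1cc(OC)c(OC)c(OC)c1OC | intermediate
4 | 1-(pentamethoxyphenyl)ethan-1-one | CC(=O)c1c(OC)c(OC)c(OC)c(OC)c1OC | intermediate
5 | 1-(2-hydroxy-3,4,5,6-tetramethoxyphenyl)ethan-1-one | CC(=O)c1c(O)c(OC)c(OC)c(OC)c1OC | intermediate
6 | ethyl 3-(trimethylsilyl)propiolate | CCOC(=O)C#C[Si](C)(C)C | starting material
7 | 1-(2-hydroxy-3,4,5,6-tetramethoxyphenyl)-5-(trimethylsilyl)pent-4-yne-1,3-dione | C[Si](C)(C)C#CC(=O)CC(=O)c1c(O)c(OC)c(OC)c(OC)c1OC | intermediate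
8 | 2-hydroxy-5,6,7,8-tetramethoxy-2-[(trimethylsilyl)ethynyl]chroman-4-one (racemic) | COc1c(OC)c(OC)c2C(=O)CC(O)(C#C[Si](C)(C)C)Oc2c1OC | intermediate
9 | 5,6,7,8-tetramethoxy-2-[(trimethylsilyl)ethynyl]-4H-chromen-4-one | COc1c(OC)c(OC)c2c(=O)cc(C#C[Si](C)(C)C)oc2c1OC | intermediate
10 | 5-hydroxy-6,7,8-trimethoxy-2-[(trimethylsilyl)ethynyl]-4H-chromen-4-one | COc1c(OC)c(O)c2c(=O)cc(C#C[Si](C)(C)C)oc2c1OC | intermediate
11 | 2-ethynyl-5-hydroxy-6,7,8-trimethoxy-4H-chromen-4-one | COc1c(OC)c(O)c2c(=O)cc(C#C)oc2c1OC | intermediate
12 | 2,3-butanedione | CC(=O)C(C)=O | starting material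
13 | 2,3-bis(trimethylsilyloxy)buta-1,3-diene | C=C(O[Si](C)(C)C)C(=C)O[Si](C)(C)C | intermediate
14 | 2-[4,5-bis(trimethylsilyloxy)cyclohexa-1,4-dien-1-yl]-5-hydroxy-6,7,8-trimethoxy-4H-chromen-4-one | COc1c(OC)c(O)c2c(=O)cc(C3=CCC(O[Si](C)(C)C)=C(O[Si](C)(C)C)C3)oc2c1OC | intermediate
15 | 2-[3,4-bis(trimethylsilyloxy)phenyl]-5-hydroxy-6,7,8-trimethoxy-4H-chromen-4-one | COc1c(OC)c(O)c2c(=O)cc(-c3ccc(O[Si](C)(C)C)c(O[Si](C)(C)C)c3)oc2c1OC | intermediate
16 | sideritiflavone, 2-(3,4-dihydroxyphenyl)-5-hydroxy-6,7,8-trimethoxy-4H-chromen-4-one | COc1c(OC)c(O)c2c(=O)cc(-c3ccc(O)c(O)c3)oc2c1OC | target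

## Step count and least certain steps

Total: 10 steps. Longest linear sequence: 9 steps (steps 1–7, 9 and 10, from 1 to 16); step 8 is a one-step branch.

**Step 9 (key step).** The alkyne is activated only through the chromone, so the cycloaddition may be too slow at temperatures that 11 tolerates. Thermal oligomerisation of the ynone, or protodesilylation of the diene by the phenol, could then outrun ring formation. The fallback uses known flavone chemistry, sets out from 5 and comes back at 16. Claisen–Schmidt condensation of 5 with 3,4-bis(benzyloxy)benzaldehyde (KOH, EtOH) should give (E)-3-[3,4-bis(benzyloxy)phenyl]-1-(2-hydroxy-3,4,5,6-tetramethoxyphenyl)prop-2-en-1-one F1. Oxidative cyclisation with catalytic I2 in DMSO at 120 °C should give 2-[3,4-bis(benzyloxy)phenyl]-5,6,7,8-tetramethoxy-4H-chromen-4-one F2, which is the same compound as A6 of the third alternative. BCl3 in CH2Cl2 at −78 → 0 °C should then remove both benzyl groups and the peri methyl group to give 16.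

**Step 5.** The diketone enol oxygen may close 6-endo-dig onto the alkyne and give a 4-pyranone, or the alkyne may lose silicon and hydrate in the acid, so ring C would not form as a chromone. The fallback builds the chromone first and the alkyne last; it sets out from 5 and comes back at 11. Claisen condensation of 5 with ethyl acetate (NaH, THF) should give 1-(2-hydroxy-3,4,5,6-tetramethoxyphenyl)butane-1,3-dione F3. H2SO4 in AcOH should cyclise it to 5,6,7,8-tetramethoxy-2-methyl-4H-chromen-4-one F4. BCl3 should cleave the peri ether to give 5-hydroxy-6,7,8-trimethoxy-2-methyl-4H-chromen-4-one F5. Riley oxidation with SeO2 in dioxane at reflux should give 5-hydroxy-6,7,8-trimethoxy-4-oxo-4H-chromene-2-carbaldehyde F6. Ohira–Bestmann homologation (dimethyl (1-diazo-2-oxopropyl)phosphonate, K2CO3, MeOH, 0 °C, quenched with AcOH as soon as the aldehyde is consumed) should then give 11.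

**Step 4.** The enolate may add in conjugate fashion to the alkynoate, the phenoxide may be O-acylated, or liberated ethoxide may strip the silyl group, so acyl substitution at carbon would not dominate. The fallback replaces acyl substitution by aldol addition and oxidation; it sets out from 5 and comes back at 7. The dianion of 5 (LiN(SiMe3)2, THF, −78 °C) should add 1,2 to 3-(trimethylsilyl)propynal to give racemic 3-hydroxy-1-(2-hydroxy-3,4,5,6-tetramethoxyphenyl)-5-(trimethylsilyl)pent-4-yn-1-one F7. Dess–Martin periodinane in CH2Cl2 should oxidise the propargylic carbinol to 7.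

**Step 10.** The quinone may over-oxidise the electron-rich enediol ether or the liberated catechol to an ortho-quinone, or silyl loss before dehydrogenation may open a dehydration path to a monophenol. The fallback moves the oxidation from the C–H level to the carbinol level; it sets out from 14 and comes back at 16. Mild acidic methanolysis of 14 (HCl, MeOH–THF, 0 °C) should give the regioisomeric acyloins 5-hydroxy-2-(4-hydroxy-5-oxocyclohex-1-en-1-yl)-6,7,8-trimethoxy-4H-chromen-4-one F8 and 5-hydroxy-2-(5-hydroxy-4-oxocyclohex-1-en-1-yl)-6,7,8-trimethoxy-4H-chromen-4-one F9 (each racemic, not separated). Cu(OAc)2 in aqueous AcOH under N2 should oxidise either carbinol to 2-(4,5-dioxocyclohex-1-en-1-yl)-5-hydroxy-6,7,8-trimethoxy-4H-chromen-4-one F10, the diketo tautomer of the catechol, which should enolise at once to 16.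

## Further compounds

F1 | step 9 | (E)-3-[3,4-bis(benzyloxy)phenyl]-1-(2-hydroxy-3,4,5,6-tetramethoxyphenyl)prop-2-en-1-one | O=C(/C=C/c1ccc(OCc2ccccc2)c(OCc2ccccc2)c1)c1c(O)c(OC)c(OC)c(OC)c1OC
F2 | step 9 | 2-[3,4-bis(benzyloxy)phenyl]-5,6,7,8-tetramethoxy-4H-chromen-4-one | COc1c(OC)c(OC)c2c(=O)cc(-c3ccc(OCc4ccccc4)c(OCc4ccccc4)c3)oc2c1OC
F3 | step 5 | 1-(2-hydroxy-3,4,5,6-tetramethoxyphenyl)butane-1,3-dione | CC(=O)CC(=O)c1c(O)c(OC)c(OC)c(OC)c1OC
F4 | step 5 | 5,6,7,8-tetramethoxy-2-methyl-4H-chromen-4-one | COc1c(OC)c(OC)c2c(=O)cc(C)oc2c1OC
F5 | step 5 | 5-hydroxy-6,7,8-trimethoxy-2-methyl-4H-chromen-4-one | COc1c(OC)c(O)c2c(=O)cc(C)oc2c1OC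
F6 | step 5 | 5-hydroxy-6,7,8-trimethoxy-4-oxo-4H-chromene-2-carbaldehyde | COc1c(OC)c(O)c2c(=O)cc(C=O)oc2c1OC
F7 | step 4 | 3-hydroxy-1-(2-hydroxy-3,4,5,6-tetramethoxyphenyl)-5-(trimethylsilyl)pent-4-yn-1-one (racemic) | C[Si](C)(C)C#CC(O)CC(=O)c1c(O)c(OC)c(OC)c(OC)c1OC
F8 | step 10 | 5-hydroxy-2-(4-hydroxy-5-oxocyclohex-1-en-1-yl)-6,7,8-trimethoxy-4H-chromen-4-one (racemic) | COc1c(OC)c(O)c2c(=O)cc(C3=CCC(O)C(=O)C3)oc2c1OC
F9 | step 10 | 5-hydroxy-2-(5-hydroxy-4-oxocyclohex-1-en-1-yl)-6,7,8-trimethoxy-4H-chromen-4-one (racemic) | COc1c(OC)c(O)c2c(=O)cc(C3=CCC(=O)C(O)C3)oc2c1OC
F10 | step 10 | 2-(4,5-dioxocyclohex-1-en-1-yl)-5-hydroxy-6,7,8-trimethoxy-4H-chromen-4-one | COc1c(OC)c(O)c2c(=O)cc(C3=CCC(=O)C(=O)C3)oc2c1OC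
A1 | alternative 1 | 3',4'-O-diphenylmethylene sideritiflavone | COc1c(OC)c(O)c2c(=O)cc(-c3ccc4OC(c5ccccc5)(c5ccccc5)Oc4c3)oc2c1OC
A2 | alternative 1 | 6,8-dibromo-2-(2,2-diphenyl-1,3-benzodioxol-5-yl)-5-hydroxy-7-methoxy-4H-chromen-4-one | COc1c(Br)c(O)c2c(=O)cc(-c3ccc4OC(c5ccccc5)(c5ccccc5)Oc4c3)oc2c1Br
A3 | alternative 1 | luteolin | O=c1cc(-c2ccc(O)c(O)c2)oc2cc(O)cc(O)c12
A4 | alternative 2 | cis-4-(tert-butyldimethylsilyloxy)-2-(2,2-dimethyl-1,3-benzodioxol-5-yl)-6,7,8-trimethoxychroman-5-ol (racemic) | COc1c(OC)c(O)c2[C@@H](O[Si](C)(C)C(C)(C)C)C[C@@H](c3ccc4OC(C)(C)Oc4c3)Oc2c1OC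
A5 | alternative 2 | 4-[cis-4-(tert-butyldimethylsilyloxy)-2-(2,2-dimethyl-1,3-benzodioxol-5-yl)-3,4-dihydro-2H-pyran-6-yl]-2,3,4-trimethoxycyclobut-2-en-1-one (racemic pyran unit, both configurations at the cyclobutenone carbon) | COC1=C(OC)C(OC)(C2=C[C@@H](O[Si](C)(C)C(C)(C)C)C[C@@H](c3ccc4OC(C)(C)Oc4c3)O2)C1=O
A6 | alternative 3 | 3',4'-bis(benzyloxy)-5,6,7,8-tetramethoxyflavone | COc1c(OC)c(OC)c2c(=O)cc(-c3ccc(OCc4ccccc4)c(OCc4ccccc4)c3)oc2c1OC
A7 | alternative 3 | 2,3,4,5-tetramethoxy-6-(trimethylsilyl)phenyl trifluoromethanesulfonate | COc1c(OC)c(OC)c(OS(=O)(=O)C(F)(F)F)c([Si](C)(C)C)c1OC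
A8 | alternative 3 | 3-[3,4-bis(benzyloxy)phenyl]prop-2-ynoic acid | OC(=O)C#Cc1ccc(OCc2ccccc2)c(OCc2ccccc2)c1
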